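**Plan**

1. Target 19 is a trans-2,3-diaryl-2,3-dihydrobenzofuran (O1; C2 with catechol ring B; C3 with resorcinol ring C; benzo ring A, C3a–C7a, with OH on C4 and the styryl arm on C6). C2 and C3 are adjacent sp3 carbons that each carry one aryl group, and the O1 oxygen on C2 can be carried as boron, so both aryl–carbon bonds can be made at once across the alkene of a ring A alkenylboronate.
2. Retrosynthetic cuts, in order: the six aryl O–CH3 bonds; the O1–C2 ether bond (leaving a C2 carbinol, that is, a C2–B bond); the C2–ring B and C3–ring C bonds together; the B–CH=CH alkene back to a ring A aldehyde; the aldehyde C–C bond (ortho-lithiation); the stilbene C=C bond.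
3. Forward: ring A stilbene by Horner–Wadsworth–Emmons olefination, formylation between its two MOM ethers, boron–Wittig olefination and exchange of pinacol for the hindered mac diol, three-component conjunctive coupling (no ring formed), C–B oxidation, acid-induced closure of the dihydrofuran (the only ring made), demethylation.
4. Stereochemistry: C3 (S) comes from the chiral palladium catalyst choosing the alkene face. C2 is set (R) in the coupling by anti addition, carried through the oxidation with retention, and finally fixed as (S), trans to ring C, when the C2 cation is captured by the ring A phenol.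

Key step: step 8

Assumption: the boron ligand cis-1,2-dimethyl-1,2-dihydroacenaphthylene-1,2-diol (mac diol) is taken as a purchasable reagent; it is otherwise one step from acenaphthoquinone and MeMgBr.

**Route**

Step 1
Reactants: 1 3,5-dihydroxybenzaldehyde
Product: 2 3,5-bis(methoxymethoxy)benzaldehyde
Conditions: MOMCl, iPr2NEt, CH2Cl2, 0 °C → rt
Reagents that add atoms: chloromethyl methyl ether, COCCl
Why: Base-mediated O-alkylation of both phenols by the reactive α-chloro ether (MOM protection) is routine and installs the groups that later direct lithiation and leave under mild acid.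

Step 2
Reactants: 2 3,5-bis(methoxymethoxy)benzaldehyde; 3 diethyl (3,4-dimethoxybenzyl)phosphonate
Product: 4 4-[(E)-2-[3,5-bis(methoxymethoxy)phenyl]ethenyl]-1,2-dimethoxybenzene
Conditions: KOtBu, THF, 0 °C → rt
Reagents that add atoms: none
Why: Horner–Wadsworth–Emmons olefination of an aryl aldehyde by a benzylic phosphonate anion adds reversibly and collapses through the less crowded oxaphosphetane, which should give the (E)-stilbene.

Step 3
Reactants: 4 4-[(E)-2-[3,5-bis(methoxymethoxy)phenyl]ethenyl]-1,2-dimethoxybenzene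
Product: 6 4-[(E)-2-(3,4-dimethoxyphenyl)ethenyl]-2,6-bis(methoxymethoxy)benzaldehyde, via aryllithium 5 (not isolated)
Conditions: n-BuLi, THF, 0 °C; then DMF, 0 °C → rt; H2O
Reagents that add atoms: N,N-dimethylformamide, CN(C)C=O
Why: Directed ortho-metalation removes the one ring proton flanked by two chelating MOM ethers much faster than any proton next to a methoxy group, and the aryllithium is formylated by DMF (Bouveault formylation).

Step 4
Reactants: 6 4-[(E)-2-(3,4-dimethoxyphenyl)ethenyl]-2,6-bis(methoxymethoxy)benzaldehyde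
Product: 7 2-[(E)-2-[4-[(E)-2-(3,4-dimethoxyphenyl)ethenyl]-2,6-bis(methoxymethoxy)phenyl]ethenyl]-4,4,5,5-tetramethyl-1,3,2-dioxaborolane
Conditions: CH2(Bpin)2, lithium 2,2,6,6-tetramethylpiperidide (LiTMP), THF, 0 °C; then 6, −78 °C → rt
Reagents that add atoms: bis(4,4,5,5-tetramethyl-1,3,2-dioxaborolan-2-yl)methane, CC1(C)OB(CB2OC(C)(C)C(C)(C)O2)OC1(C)C
Why: Boron–Wittig olefination, in which the α-boryl carbanion adds to the aldehyde and the adduct loses a boron-bound oxygen by syn elimination, is known to turn aldehydes into (E)-alkenyl pinacol boronates.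

Step 5
Reactants: 7 2-[(E)-2-[4-[(E)-2-(3,4-dimethoxyphenyl)ethenyl]-2,6-bis(methoxymethoxy)phenyl]ethenyl]-4,4,5,5-tetramethyl-1,3,2-dioxaborolane
Product: 8 [(E)-2-[4-[(E)-2-(3,4-dimethoxyphenyl)ethenyl]-2,6-bis(methoxymethoxy)phenyl]ethenyl]boronic acid
Conditions: NaIO4, NH4OAc, acetone/H2O, rt
Reagents that add atoms: water, O
Why: Oxidative cleavage by periodate of the pinacol freed in the hydrolysis equilibrium pulls the ester over to the boronic acid at near-neutral pH, which spares the MOM ethers and both alkenes (boronic ester deprotection).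

Step 6
Reactants: 8 [(E)-2-[4-[(E)-2-(3,4-dimethoxyphenyl)ethenyl]-2,6-bis(methoxymethoxy)phenyl]ethenyl]boronic acid
Product: 9 mac ester of 8 (cyclic boronate of 8 with cis-1,2-dimethyl-1,2-dihydroacenaphthylene-1,2-diol)
Conditions: mac diol, MgSO4, CH2Cl2, rt
Reagents that add atoms: cis-1,2-dimethyl-1,2-dihydroacenaphthylene-1,2-diol (mac diol), O[C@]1(C)c2cccc3cccc(c23)[C@]1(C)O
Why: Dehydrative esterification of a boronic acid by a rigid cis-1,2-diol is fast and gives the hindered boronate whose shielded oxygens disfavour direct boron-to-palladium transmetalation in step 8.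

Step 7
Reactants: 10 3,5-dimethoxyphenol
Product: 11 3,5-dimethoxyphenyl trifluoromethanesulfonate
Conditions: Tf2O, pyridine, CH2Cl2, 0 °C
Reagents that add atoms: trifluoromethanesulfonic anhydride, O=S(=O)(OS(=O)(=O)C(F)(F)F)C(F)(F)F
Why: O-Sulfonylation of the phenol by triflic anhydride is routine and gives a halide-free electrophile for the palladium step.

Step 8
Reactants: 9 mac ester of 8; 12 4-bromo-1,2-dimethoxybenzene; 11 3,5-dimethoxyphenyl trifluoromethanesulfonate
Product: 15 mac boronate of (1R,2S)-1-(3,4-dimethoxyphenyl)-2-(3,5-dimethoxyphenyl)-2-[4-[(E)-2-(3,4-dimethoxyphenyl)ethenyl]-2,6-bis(methoxymethoxy)phenyl]ethane (boron on C1), via aryllithium 13 (not isolated), via ate complex 14 (not isolated)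
Conditions: 12, n-BuLi, THF, −78 °C; then 9, −78 °C → rt; then 11, Pd(OAc)2 (3 mol %), MandyPhos ligand 1,1'-bis(diphenylphosphino)-2,2'-bis[α-(dimethylamino)benzyl]ferrocene (single enantiomer, 3.6 mol %), THF, 60 °C
Reagents that add atoms: none
Why: Aryllithium 13 adds to boron of 9 to give ate complex 14; oxidative addition of 11 to zerovalent palladium gives a cationic arylpalladium species (divalent palladium) that binds the alkene of 14 and induces a 1,2-shift of ring B from boron to C2 anti to palladium on C3, after which reductive elimination forms the C3–ring C bond. The closest known reaction is the palladium-catalysed enantioselective conjunctive cross-coupling of β-substituted alkenylboron ate complexes that carry the mac ligand, applied here to a β-aryl group with two ortho substituents. No ring closes. C3 (S) is set by the chiral ferrocenyl bisphosphine, whose enantiomer is chosen so that palladium sits on the Re face of C3, and C2 (R) follows from the stereospecific anti addition across the (E)-alkene. The step needs the metallate shift to outrun direct transfer of an organic group from boron to palladium (Suzuki–Miyaura coupling), which the shielding mac diol on boron secures, and it needs the stilbene to stay untouched, which holds because only the alkene attached to the anionic boron is nucleophilic enough for the cationic palladium. Bromine–lithium exchange with n-BuLi leaves 1-bromobutane and no lithium halide, so halide inhibition of the catalyst is avoided.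

Step 9
Reactants: 15 mac boronate of the (1R,2S)-1,1,2-triarylethane
Product: 16 (1R,2S)-1-(3,4-dimethoxyphenyl)-2-(3,5-dimethoxyphenyl)-2-[4-[(E)-2-(3,4-dimethoxyphenyl)ethenyl]-2,6-bis(methoxymethoxy)phenyl]ethan-1-ol
Conditions: H2O2, NaOH, THF/H2O, 0 °C → rt
Reagents that add atoms: hydrogen peroxide, OO
Why: Oxidation of the carbon–boron bond by alkaline hydrogen peroxide proceeds by 1,2-shift of the benzylic carbon from boron to oxygen with retention, so the (1R) configuration of 15 becomes that of the carbinol, and the electron-rich stilbene is inert to the nucleophilic oxidant.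

Step 10
Reactants: 16 (1R,2S)-1-(3,4-dimethoxyphenyl)-2-(3,5-dimethoxyphenyl)-2-[4-[(E)-2-(3,4-dimethoxyphenyl)ethenyl]-2,6-bis(methoxymethoxy)phenyl]ethan-1-ol
Product: 18 (2S,3S)-2-(3,4-dimethoxyphenyl)-3-(3,5-dimethoxyphenyl)-6-[(E)-2-(3,4-dimethoxyphenyl)ethenyl]-2,3-dihydro-1-benzofuran-4-ol, via triol 17 (not isolated)
Conditions: HCl, MeOH, 40 °C
Reagents that add atoms: none
Why: Acid-catalysed methanolysis removes both MOM acetals and ionises the alkoxy-stabilised benzylic alcohol, and either of the two equivalent ortho phenols of ring A captures the planar C2 cation on the face away from ring C (SN1 cycloetherification), which should give the trans (2S,3S) five-membered ether while C3 is not touched.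

Step 11
Reactants: 18 (2S,3S)-2-(3,4-dimethoxyphenyl)-3-(3,5-dimethoxyphenyl)-6-[(E)-2-(3,4-dimethoxyphenyl)ethenyl]-2,3-dihydro-1-benzofuran-4-ol
Product: 19 (2S,3S)-2-(3,4-dihydroxyphenyl)-3-(3,5-dihydroxyphenyl)-6-[(E)-2-(3,4-dihydroxyphenyl)ethenyl]-2,3-dihydro-1-benzofuran-4-ol
Conditions: BBr3, CH2Cl2, −78 °C → rt; then H2O
Reagents that add atoms: none
Why: Cleavage of aryl methyl ethers by BBr3 (Lewis acid activation of oxygen, then bromide attack on methyl) has precedent both on stilbene catechol ethers and on 2,3-diaryl-2,3-dihydrobenzofurans, and the trans arrangement is the stable one, so a reversible opening at C2–O1 would re-close to the same diastereomer.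

**Compound list**

1 | 3,5-dihydroxybenzaldehyde | O=Cc1cc(O)cc(O)c1 | starting material
2 | 3,5-bis(methoxymethoxy)benzaldehyde | COCOc1cc(C=O)cc(OCOC)c1 | intermediate
3 | diethyl (3,4-dimethoxybenzyl)phosphonate | CCOP(=O)(Cc1ccc(OC)c(OC)c1)OCC | starting material
4 | 4-[(E)-2-[3,5-bis(methoxymethoxy)phenyl]ethenyl]-1,2-dimethoxybenzene | COCOc1cc(/C=C/c2ccc(OC)c(OC)c2)cc(OCOC)c1 | intermediate
5 | [4-[(E)-2-(3,4-dimethoxyphenyl)ethenyl]-2,6-bis(methoxymethoxy)phenyl]lithium | COCOc1cc(/C=C/c2ccc(OC)c(OC)c2)cc(OCOC)c1[Li] | intermediate (not isolated)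
6 | 4-[(E)-2-(3,4-dimethoxyphenyl)ethenyl]-2,6-bis(methoxymethoxy)benzaldehyde | COCOc1cc(/C=C/c2ccc(OC)c(OC)c2)cc(OCOC)c1C=O | intermediate
7 | 2-[(E)-2-[4-[(E)-2-(3,4-dimethoxyphenyl)ethenyl]-2,6-bis(methoxymethoxy)phenyl]ethenyl]-4,4,5,5-tetramethyl-1,3,2-dioxaborolane | COCOc1cc(/C=C/c2ccc(OC)c(OC)c2)cc(OCOC)c1/C=C/B1OC(C)(C)C(C)(C)O1 | intermediate
8 | [(E)-2-[4-[(E)-2-(3,4-dimethoxyphenyl)ethenyl]-2,6-bis(methoxymethoxy)phenyl]ethenyl]boronic acid | COCOc1cc(/C=C/c2ccc(OC)c(OC)c2)cc(OCOC)c1/C=C/B(O)O | intermediate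
9 | mac ester of 8 (cyclic boronate with cis-1,2-dimethyl-1,2-dihydroacenaphthylene-1,2-diol) | COCOc1cc(/C=C/c2ccc(OC)c(OC)c2)cc(OCOC)c1/C=C/B1O[C@]2(C)c3cccc4cccc(c34)[C@]2(C)O1 | intermediate
10 | 3,5-dimethoxyphenol | COc1cc(O)cc(OC)c1 | starting material
11 | 3,5-dimethoxyphenyl trifluoromethanesulfonate | COc1cc(OC)cc(OS(=O)(=O)C(F)(F)F)c1 | intermediate
12 | 4-bromo-1,2-dimethoxybenzene | COc1ccc(Br)cc1OC | starting material
13 | (3,4-dimethoxyphenyl)lithium | [Li]c1ccc(OC)c(OC)c1 | intermediate (not isolated)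
14 | lithium ate complex of 9 and 13 (boron carries the alkenyl group, the 3,4-dimethoxyphenyl group and the mac diolate) | [Li+].COCOc1cc(/C=C/c2ccc(OC)c(OC)c2)cc(OCOC)c1/C=C/[B-]1(c2ccc(OC)c(OC)c2)O[C@]2(C)c3cccc4cccc(c34)[C@]2(C)O1 | intermediate (not isolated)
15 | mac boronate of (1R,2S)-1-(3,4-dimethoxyphenyl)-2-(3,5-dimethoxyphenyl)-2-[4-[(E)-2-(3,4-dimethoxyphenyl)ethenyl]-2,6-bis(methoxymethoxy)phenyl]ethane, boron on C1 (C1 = future C2, C2 = future C3) | COCOc1cc(/C=C/c2ccc(OC)c(OC)c2)cc(OCOC)c1[C@H](c1cc(OC)cc(OC)c1)[C@@H](B1O[C@]2(C)c3cccc4cccc(c34)[C@]2(C)O1)c1ccc(OC)c(OC)c1 | intermediate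
16 | (1R,2S)-1-(3,4-dimethoxyphenyl)-2-(3,5-dimethoxyphenyl)-2-[4-[(E)-2-(3,4-dimethoxyphenyl)ethenyl]-2,6-bis(methoxymethoxy)phenyl]ethan-1-ol | COCOc1cc(/C=C/c2ccc(OC)c(OC)c2)cc(OCOC)c1[C@H](c1cc(OC)cc(OC)c1)[C@@H](O)c1ccc(OC)c(OC)c1 | intermediate
17 | 2-[(1S,2R)-2-(3,4-dimethoxyphenyl)-1-(3,5-dimethoxyphenyl)-2-hydroxyethyl]-5-[(E)-2-(3,4-dimethoxyphenyl)ethenyl]benzene-1,3-diol | Oc1cc(/C=C/c2ccc(OC)c(OC)c2)cc(O)c1[C@H](c1cc(OC)cc(OC)c1)[C@@H](O)c1ccc(OC)c(OC)c1 | intermediate (not isolated)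
18 | (2S,3S)-2-(3,4-dimethoxyphenyl)-3-(3,5-dimethoxyphenyl)-6-[(E)-2-(3,4-dimethoxyphenyl)ethenyl]-2,3-dihydro-1-benzofuran-4-ol (trans) | COc1cc(OC)cc([C@H]2c3c(O)cc(/C=C/c4ccc(OC)c(OC)c4)cc3O[C@@H]2c2ccc(OC)c(OC)c2)c1 | intermediate
19 | (2S,3S)-2-(3,4-dihydroxyphenyl)-3-(3,5-dihydroxyphenyl)-6-[(E)-2-(3,4-dihydroxyphenyl)ethenyl]-2,3-dihydro-1-benzofuran-4-ol (trans) | Oc1cc(O)cc([C@H]2c3c(O)cc(/C=C/c4ccc(O)c(O)c4)cc3O[C@@H]2c2ccc(O)c(O)c2)c1 | target

**Step count and risks**

Total: 11 steps. Longest linear sequence: 10 steps (steps 1–6 and 8–11, from 1 to 19); step 7 is a one-step side branch.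

Risk 1, step 8. The two ortho MOM ethers of the β-aryl group may keep the cationic palladium off the alkene. The ate complex would then hand an aryl or alkenyl group directly to palladium (biaryl or stilbene by-products), the boronate could be lost by protonation, or the face selectivity at C3 could drop. The fallback sets out from aldehyde 6 and comes back at dihydrobenzofuran 18:
- Henry condensation of 6 with nitromethane (NH4OAc, 90 °C) should give (E)-nitroalkene F1.
- Rhodium-catalysed asymmetric conjugate addition of 3,5-dimethoxyphenylboronic acid ([RhCl(C2H4)2]2, chiral diene ligand, KOH, dioxane/H2O) sets C3 in (S)-nitroalkane F2.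
- A buffered reductive Nef reaction (NaOMe, then TiCl3/NH4OAc) gives (S)-diarylacetaldehyde F3, which is used at once because its α-centre can epimerise.
- Addition of 3,4-dimethoxyphenylmagnesium bromide at −78 °C gives alcohol F4 as a pair of carbinol epimers, one of which is 16.
- Both epimers pass through the same C2 cation under the conditions of step 10 and converge on 18.

Risk 2, step 11. Sixfold ether cleavage may stop short, and the Lewis acid together with HBr may ionise the C2–O1 bond (ring opening, then elimination towards a triarylethene with loss of the C3 centre) or add to the stilbene. The fallback changes the phenol protecting group from methyl to benzyl; it sets out from aldehyde 2 and comes back at target 19: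
- Arbuzov reaction of commercial 3,4-bis(benzyloxy)benzyl chloride with P(OEt)3 gives phosphonate F5.
- The operations of steps 2–6 then give in turn stilbene F6, aryllithium F7 (in the flask), aldehyde F8, pinacol boronate F9, boronic acid F10 and mac boronate F11.
- Commercial 3,5-bis(benzyloxy)phenol is converted into triflate F12 as in step 7.
- Commercial 4-bromo-1,2-bis(benzyloxy)benzene and n-BuLi give aryllithium F13, which forms ate complex F14 with F11 and, under the conditions of step 8 with F12, boronate F15.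
- Oxidation as in step 9 gives alcohol F16, and HCl/MeOH gives, through triol F17, the hexabenzyl dihydrobenzofuran F18.
- BCl3 with pentamethylbenzene as cation scavenger (CH2Cl2, −78 °C) removes the six benzyl groups at low temperature, without hydrogenation of the stilbene, to give 19.

Risk 3, step 10. The C2 cation may lose the C3 proton to give a triarylethene whose re-protonation scrambles C3, or an aryl group may bridge and migrate, so that enantiopurity or constitution erodes. The fallback closes the ring by SN2 displacement instead of through the cation; it sets out from boronate 15 and comes back at 18: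
- HCl/MeOH at room temperature removes the MOM groups while boron still occupies C2, giving bis-phenol boronate F19.
- Oxidation with NaBO3·4H2O (THF/H2O) gives triol 17, which is now isolated.
- A Mitsunobu reaction (PPh3, DIAD, THF, 0 °C) lets a ring A phenol displace the activated (R)-carbinol oxygen with inversion, which gives (2S,3S)-18 directly.

**Further compounds**

F1 | step 8 | 5-[(E)-2-(3,4-dimethoxyphenyl)ethenyl]-1,3-bis(methoxymethoxy)-2-[(E)-2-nitroethenyl]benzene | COCOc1cc(/C=C/c2ccc(OC)c(OC)c2)cc(OCOC)c1/C=C/[N+](=O)[O-]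
F2 | step 8 | 2-[(1S)-1-(3,5-dimethoxyphenyl)-2-nitroethyl]-5-[(E)-2-(3,4-dimethoxyphenyl)ethenyl]-1,3-bis(methoxymethoxy)benzene | COCOc1cc(/C=C/c2ccc(OC)c(OC)c2)cc(OCOC)c1[C@H](c1cc(OC)cc(OC)c1)C[N+](=O)[O-]
F3 | step 8 | (2S)-2-(3,5-dimethoxyphenyl)-2-[4-[(E)-2-(3,4-dimethoxyphenyl)ethenyl]-2,6-bis(methoxymethoxy)phenyl]acetaldehyde | COCOc1cc(/C=C/c2ccc(OC)c(OC)c2)cc(OCOC)c1[C@H](c1cc(OC)cc(OC)c1)C=O
F4 | step 8 | (1RS,2S)-1-(3,4-dimethoxyphenyl)-2-(3,5-dimethoxyphenyl)-2-[4-[(E)-2-(3,4-dimethoxyphenyl)ethenyl]-2,6-bis(methoxymethoxy)phenyl]ethan-1-ol (16 and its C1 epimer) | COCOc1cc(/C=C/c2ccc(OC)c(OC)c2)cc(OCOC)c1[C@H](c1cc(OC)cc(OC)c1)C(O)c1ccc(OC)c(OC)c1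
F5 | step 11 | diethyl [3,4-bis(benzyloxy)benzyl]phosphonate | CCOP(=O)(Cc1ccc(OCc2ccccc2)c(OCc2ccccc2)c1)OCC
F6 | step 11 | 1,2-bis(benzyloxy)-4-[(E)-2-[3,5-bis(methoxymethoxy)phenyl]ethenyl]benzene | COCOc1cc(/C=C/c2ccc(OCc3ccccc3)c(OCc3ccccc3)c2)cc(OCOC)c1
F7 | step 11 | [4-[(E)-2-[3,4-bis(benzyloxy)phenyl]ethenyl]-2,6-bis(methoxymethoxy)phenyl]lithium | COCOc1cc(/C=C/c2ccc(OCc3ccccc3)c(OCc3ccccc3)c2)cc(OCOC)c1[Li]
F8 | step 11 | 4-[(E)-2-[3,4-bis(benzyloxy)phenyl]ethenyl]-2,6-bis(methoxymethoxy)benzaldehyde | COCOc1cc(/C=C/c2ccc(OCc3ccccc3)c(OCc3ccccc3)c2)cc(OCOC)c1C=O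
F9 | step 11 | pinacol (E)-alkenylboronate from F8 (benzyl analogue of 7) | COCOc1cc(/C=C/c2ccc(OCc3ccccc3)c(OCc3ccccc3)c2)cc(OCOC)c1/C=C/B1OC(C)(C)C(C)(C)O1
F10 | step 11 | (E)-alkenylboronic acid from F9 (benzyl analogue of 8) | COCOc1cc(/C=C/c2ccc(OCc3ccccc3)c(OCc3ccccc3)c2)cc(OCOC)c1/C=C/B(O)O
F11 | step 11 | mac ester of F10 (benzyl analogue of 9) | COCOc1cc(/C=C/c2ccc(OCc3ccccc3)c(OCc3ccccc3)c2)cc(OCOC)c1/C=C/B1O[C@]2(C)c3cccc4cccc(c34)[C@]2(C)O1
F12 | step 11 | 3,5-bis(benzyloxy)phenyl trifluoromethanesulfonate | FC(F)(F)S(=O)(=O)Oc1cc(OCc2ccccc2)cc(OCc2ccccc2)c1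
F13 | step 11 | [3,4-bis(benzyloxy)phenyl]lithium | [Li]c1ccc(OCc2ccccc2)c(OCc2ccccc2)c1
F14 | step 11 | lithium ate complex of F11 and F13 (benzyl analogue of 14) | [Li+].COCOc1cc(/C=C/c2ccc(OCc3ccccc3)c(OCc3ccccc3)c2)cc(OCOC)c1/C=C/[B-]1(c2ccc(OCc3ccccc3)c(OCc3ccccc3)c2)O[C@]2(C)c3cccc4cccc(c34)[C@]2(C)O1
F15 | step 11 | (1R,2S)-mac boronate, analogue of 15 with benzyl in place of each of the six methyl groups | COCOc1cc(/C=C/c2ccc(OCc3ccccc3)c(OCc3ccccc3)c2)cc(OCOC)c1[C@H](c1cc(OCc2ccccc2)cc(OCc2ccccc2)c1)[C@@H](B1O[C@]2(C)c3cccc4cccc(c34)[C@]2(C)O1)c1ccc(OCc2ccccc2)c(OCc2ccccc2)c1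
F16 | step 11 | (1R,2S)-alcohol, hexabenzyl analogue of 16 | COCOc1cc(/C=C/c2ccc(OCc3ccccc3)c(OCc3ccccc3)c2)cc(OCOC)c1[C@H](c1cc(OCc2ccccc2)cc(OCc2ccccc2)c1)[C@@H](O)c1ccc(OCc2ccccc2)c(OCc2ccccc2)c1
F17 | step 11 | triol, hexabenzyl analogue of 17 | Oc1cc(/C=C/c2ccc(OCc3ccccc3)c(OCc3ccccc3)c2)cc(O)c1[C@H](c1cc(OCc2ccccc2)cc(OCc2ccccc2)c1)[C@@H](O)c1ccc(OCc2ccccc2)c(OCc2ccccc2)c1
F18 | step 11 | (2S,3S)-2-[3,4-bis(benzyloxy)phenyl]-3-[3,5-bis(benzyloxy)phenyl]-6-[(E)-2-[3,4-bis(benzyloxy)phenyl]ethenyl]-2,3-dihydro-1-benzofuran-4-ol | c1ccccc1COc1cc(OCc2ccccc2)cc([C@H]2c3c(O)cc(/C=C/c4ccc(OCc5ccccc5)c(OCc5ccccc5)c4)cc3O[C@@H]2c2ccc(OCc3ccccc3)c(OCc3ccccc3)c2)c1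
F19 | step 10 | mac boronate of (1R,2S)-1-(3,4-dimethoxyphenyl)-2-(3,5-dimethoxyphenyl)-2-[4-[(E)-2-(3,4-dimethoxyphenyl)ethenyl]-2,6-dihydroxyphenyl]ethane, boron on C1 | Oc1cc(/C=C/c2ccc(OC)c(OC)c2)cc(O)c1[C@H](c1cc(OC)cc(OC)c1)[C@@H](B1O[C@]2(C)c3cccc4cccc(c34)[C@]2(C)O1)c1ccc(OC)c(OC)c1
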